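**Retrosynthetic overview**
- The strategy rests on ring A of unit 1 (the 6-linked 5,7-dihydroxyflavone). Its biaryl carbon C6 lies between the two hydroxyl-bearing carbons C5 and C7, so C5–C6–C7 is an arylmalonyl unit. C4a, C8a and C8 correspond to C5, C6 and the methyl carbon of a 2-aryl-6-methyl-4-pyranone.
- Target 14 comes from 13 by cleavage of the peri 5-methyl ether of unit 2 only.
- 13 comes from pyranone 4 and arylmalonyl dichloride 10 by a [3+3] benzannulation that forms C7–C8 and C4a–C5. Ring A of unit 1 is the last ring closed; every other ring is brought in preformed.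
- 10 comes from commercial 5,7,4'-trimethoxyflavone 5 by 8-iodination, malonate arylation, ester cleavage and chlorination. 4 comes from pentane-2,4-dione and methyl 4-methoxybenzoate through a 1,3,5-triketone (pyranone ring of unit 1 closed in step 2).

Key step: step 7

Assumption: the target SMILES defines no configuration at the tetra-ortho-substituted biaryl axis, so the axis is formed without control (13 and 14 racemic if the axis is configurationally stable).

**Route**

Step 1
Reactants: 1 pentane-2,4-dione; 2 methyl 4-methoxybenzoate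
Product: 3 1-(4-methoxyphenyl)hexane-1,3,5-trione
Conditions: NaH (4 equiv), 1 (1.5 equiv), DME, reflux; then cold aq. HCl
Reagents that add atoms: none
Why: Excess NaH generates the 1,3-dianion of the diketone, whose terminal carbon is acylated by the non-enolisable aryl ester (Claisen-type aroylation of a β-diketone dianion); the product is held as its polyanion, and the excess of 1 limits aroylation at the second methyl group.

Step 2
Reactants: 3 1-(4-methoxyphenyl)hexane-1,3,5-trione
Product: 4 2-(4-methoxyphenyl)-6-methyl-4H-pyran-4-one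
Conditions: conc. H2SO4, 0 °C; poured onto ice
Reagents that add atoms: none
Why: Acid-mediated cyclodehydration of a 1,3,5-triketone, in which the terminal enol oxygen adds to the other terminal carbonyl and water is lost, is the standard route to 2,6-disubstituted 4-pyranones.

Step 3
Reactants: 5 5,7-dimethoxy-2-(4-methoxyphenyl)-4H-chromen-4-one (5,7,4'-trimethoxyflavone)
Product: 6 8-iodo-5,7-dimethoxy-2-(4-methoxyphenyl)-4H-chromen-4-one
Conditions: I2, CF3CO2Ag, CH2Cl2, 0 °C to rt, dark
Reagents that add atoms: iodine (I2), SMILES II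
Why: Electrophilic aromatic iodination with silver-activated iodine should occur on the phloroglucinol-type ring A, and in 5-O-alkyl flavones C8 (between O1 and the 7-methoxy group) is expected to react in preference to C6, which is flanked by two methoxy groups.

Step 4
Reactants: 6 8-iodo-5,7-dimethoxy-2-(4-methoxyphenyl)-4H-chromen-4-one; 7 di-tert-butyl malonate
Product: 8 di-tert-butyl 2-[5,7-dimethoxy-2-(4-methoxyphenyl)-4-oxo-4H-chromen-8-yl]malonate
Conditions: Pd(OAc)2 (5 mol%), P(t-Bu)3·HBF4 (10 mol%), K3PO4 (3 equiv), 7 (1.5 equiv), toluene, 80 °C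
Reagents that add atoms: none
Why: Palladium-catalysed α-arylation of a malonate (Hartwig type), in which the bulky electron-rich phosphine promotes oxidative addition into the hindered electron-rich C8–I bond and reductive elimination of the aryl malonate; tert-butyl esters are chosen so that the diacid can later be released without hydroxide.

Step 5
Reactants: 8 di-tert-butyl 2-[5,7-dimethoxy-2-(4-methoxyphenyl)-4-oxo-4H-chromen-8-yl]malonate
Product: 9 2-[5,7-dimethoxy-2-(4-methoxyphenyl)-4-oxo-4H-chromen-8-yl]malonic acid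
Conditions: CF3CO2H–CH2Cl2 (1:2), 0 °C to rt; evaporated below 25 °C, toluene co-evaporation, Et2O trituration
Reagents that add atoms: none
Why: Acidolysis of tert-butyl esters (loss of 2-methylpropene) frees the arylmalonic acid without aqueous base, so the pyranone ring of the flavone is not exposed to hydroxide, and keeping the temperature at or below rt should avoid decarboxylation.

Step 6
Reactants: 9 2-[5,7-dimethoxy-2-(4-methoxyphenyl)-4-oxo-4H-chromen-8-yl]malonic acid
Product: 10 2-[5,7-dimethoxy-2-(4-methoxyphenyl)-4-oxo-4H-chromen-8-yl]malonyl dichloride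
Conditions: 1-chloro-N,N,2-trimethylprop-1-en-1-amine (2.2 equiv), CH2Cl2, 0 °C to rt; concentrated and used crude
Reagents that add atoms: 1-chloro-N,N,2-trimethylprop-1-en-1-amine (Ghosez reagent), SMILES CC(C)=C(Cl)N(C)C
Why: The α-chloroenamine converts carboxylic acids into acid chlorides under neutral conditions with only an amide as by-product, so no HCl or oxalyl-type electrophile is present to turn the basic flavone carbonyl into a 4-chloroflavylium salt; any aryl(chlorocarbonyl)ketene formed by loss of HCl converges on the same intermediate in step 7.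

Step 7
Reactants: 4 2-(4-methoxyphenyl)-6-methyl-4H-pyran-4-one; 10 2-[5,7-dimethoxy-2-(4-methoxyphenyl)-4-oxo-4H-chromen-8-yl]malonyl dichloride
Product: 13 6-[5,7-dimethoxy-2-(4-methoxyphenyl)-4-oxo-4H-chromen-8-yl]-5,7-dihydroxy-2-(4-methoxyphenyl)-4H-chromen-4-one, via lithium dienolate 11 (not isolated), via acylketene 12 (not isolated)
Conditions: 4 (2.2 equiv), LiN(SiMe3)2 (2.2 equiv), THF, −78 °C; then 10 (1.0 equiv) in THF, −78 °C to rt, finally 40 °C; aq. HCl (excess 4 recovered)
Reagents that add atoms: none
Why: Proposed new method: LiN(SiMe3)2 removes a proton from the 6-methyl group of 4 to give the cross-conjugated dienolate 11, nucleophilic at the exocyclic carbon and at ring C5; one equivalent of 11 acts as base on the acidic malonyl C–H of 10 (giving the aryl(chlorocarbonyl)ketene and returning 4), a second adds through its exocyclic carbon to form the future C7–C8 bond, and on warming the stabilised chloro enolate loses chloride to give acylketene 12. Enolisation of the CH2 group of 12 towards the pyranone gives a dienylketene in which ring C5 closes onto the ketene carbon (6π-electrocyclisation, or the equivalent 6-exo-trig Claisen acylation if the acyl chloride is still in place), forming the C4a–C5 bond and the carbocyclic ring A of unit 1; tautomerisation of the cyclohexadienone then gives the chelated 5,7-dihydroxy arene. The closest known reactions are the vinylogous Claisen acylation of 2-methyl-4-pyranone anions at the methyl carbon, the two-fold C-acylation of enol derivatives by malonyl dichlorides (Effenberger-type [3+3] cyclisation) and the biomimetic Claisen cyclisation of 3,5,7-triketo acid derivatives to phloroglucinols. No stereocentre is formed; the step needs C-acylation at both carbon termini and an intramolecular second acylation, which should be secured by the lithium counter-ion in THF, by the absence of free amide base when 10 is added, by the fact that closure through oxygen would require a four- or eight-membered ring, and by the aromatisation that makes the carbocyclisation irreversible. Because O1 and C4 are fixed in the pyranone and the malonyl unit is symmetric, the aryl group can only end at C6 whichever terminus is acylated first.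

Step 8
Reactants: 13 6-[5,7-dimethoxy-2-(4-methoxyphenyl)-4-oxo-4H-chromen-8-yl]-5,7-dihydroxy-2-(4-methoxyphenyl)-4H-chromen-4-one
Product: 14 5,7-dihydroxy-6-[5-hydroxy-7-methoxy-2-(4-methoxyphenyl)-4-oxo-4H-chromen-8-yl]-2-(4-methoxyphenyl)-4H-chromen-4-one (target)
Conditions: BCl3 (1 M in CH2Cl2, 5 equiv), CH2Cl2, −78 to 0 °C; then MeOH, aq. HCl
Reagents that add atoms: none
Why: Chelation-controlled ether cleavage, in which BCl3 bridges the C4 carbonyl and the peri 5-methoxy oxygen of unit 2 and chloride removes that methyl group, while the 7-methoxy and the two anisyl methoxy groups lack such a chelate and should survive at or below 0 °C; the phenols of unit 1 are only borylated transiently and are freed on work-up.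

**Compound list**

1 | pentane-2,4-dione | CC(=O)CC(C)=O | starting material
2 | methyl 4-methoxybenzoate | COC(=O)c1ccc(OC)cc1 | starting material
3 | 1-(4-methoxyphenyl)hexane-1,3,5-trione | COc1ccc(cc1)C(=O)CC(=O)CC(C)=O | intermediate
4 | 2-(4-methoxyphenyl)-6-methyl-4H-pyran-4-one | COc1ccc(cc1)-c1cc(=O)cc(C)o1 | intermediate
5 | 5,7-dimethoxy-2-(4-methoxyphenyl)-4H-chromen-4-one | COc1ccc(cc1)-c1cc(=O)c2c(OC)cc(OC)cc2o1 | starting material
6 | 8-iodo-5,7-dimethoxy-2-(4-methoxyphenyl)-4H-chromen-4-one | COc1ccc(cc1)-c1cc(=O)c2c(OC)cc(OC)c(I)c2o1 | intermediate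
7 | di-tert-butyl malonate | CC(C)(C)OC(=O)CC(=O)OC(C)(C)C | starting material
8 | di-tert-butyl 2-[5,7-dimethoxy-2-(4-methoxyphenyl)-4-oxo-4H-chromen-8-yl]malonate | CC(C)(C)OC(=O)C(C(=O)OC(C)(C)C)c1c(OC)cc(OC)c2c(=O)cc(-c3ccc(OC)cc3)oc12 | intermediate
9 | 2-[5,7-dimethoxy-2-(4-methoxyphenyl)-4-oxo-4H-chromen-8-yl]malonic acid | OC(=O)C(C(=O)O)c1c(OC)cc(OC)c2c(=O)cc(-c3ccc(OC)cc3)oc12 | intermediate
10 | 2-[5,7-dimethoxy-2-(4-methoxyphenyl)-4-oxo-4H-chromen-8-yl]malonyl dichloride | O=C(Cl)C(C(=O)Cl)c1c(OC)cc(OC)c2c(=O)cc(-c3ccc(OC)cc3)oc12 | intermediate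
11 | lithium 2-(4-methoxyphenyl)-6-methylidene-6H-pyran-4-olate (lithium dienolate of 4) | [Li+].[O-]C1=CC(=C)OC(=C1)c1ccc(OC)cc1 | intermediate
12 | 2-[5,7-dimethoxy-2-(4-methoxyphenyl)-4-oxo-4H-chromen-8-yl]-4-[6-(4-methoxyphenyl)-4-oxo-4H-pyran-2-yl]-3-oxobut-1-en-1-one (acylketene) | O=C=C(C(=O)Cc1cc(=O)cc(o1)-c1ccc(OC)cc1)c1c(OC)cc(OC)c2c(=O)cc(-c3ccc(OC)cc3)oc12 | intermediate
13 | 6-[5,7-dimethoxy-2-(4-methoxyphenyl)-4-oxo-4H-chromen-8-yl]-5,7-dihydroxy-2-(4-methoxyphenyl)-4H-chromen-4-one | COc1ccc(cc1)-c1cc(=O)c2c(O)c(-c3c(OC)cc(OC)c4c(=O)cc(-c5ccc(OC)cc5)oc34)c(O)cc2o1 | intermediate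
14 | 5,7-dihydroxy-6-[5-hydroxy-7-methoxy-2-(4-methoxyphenyl)-4-oxo-4H-chromen-8-yl]-2-(4-methoxyphenyl)-4H-chromen-4-one | COc1ccc(-c2cc(=O)c3c(O)c(-c4c(OC)cc(O)c5c(=O)cc(-c6ccc(OC)cc6)oc45)c(O)cc3o2)cc1 | target

**Step count**
Total steps: 8. Longest linear sequence: 6 steps (5 → 6 → 8 → 9 → 10 → 13 → 14); the pyranone branch (steps 1 and 2) joins at step 7.

**Steps most likely to fail**

1. Step 7 (labelled "Proposed new method:"). The dienolate may be acylated on oxygen, or the acylketene may be captured by a second dienolate faster than it cyclises, giving open-chain bis-pyranonyl diketones instead of the arene. The fallback uses known chemistry: the C6–C8'' bond is made by Suzuki–Miyaura coupling. It sets out from 6 and comes back at 14.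
   - Commercial acacetin (5,7-dihydroxy-2-(4-methoxyphenyl)-4H-chromen-4-one) is benzylated at the non-chelated 7-hydroxyl (BnBr, K2CO3, acetone) to 7-benzyloxy-5-hydroxy-2-(4-methoxyphenyl)-4H-chromen-4-one F1.
   - F1 is iodinated ortho to the free 5-hydroxyl (benzyltrimethylammonium dichloroiodate, CaCO3, CH2Cl2–MeOH) to 7-benzyloxy-5-hydroxy-6-iodo-2-(4-methoxyphenyl)-4H-chromen-4-one F2.
   - F2 is methylated at O5 (MeI, K2CO3, DMF) to 7-benzyloxy-6-iodo-5-methoxy-2-(4-methoxyphenyl)-4H-chromen-4-one F3.
   - Iodide 6 is borylated (bis(pinacolato)diboron, PdCl2(dppf), KOAc, dioxane, 90 °C) to 5,7-dimethoxy-2-(4-methoxyphenyl)-8-(4,4,5,5-tetramethyl-1,3,2-dioxaborolan-2-yl)-4H-chromen-4-one F4.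
   - F4 and F3 are coupled (Pd(OAc)2, SPhos, K3PO4, toluene–H2O, 100 °C) to 7-benzyloxy-6-[5,7-dimethoxy-2-(4-methoxyphenyl)-4-oxo-4H-chromen-8-yl]-5-methoxy-2-(4-methoxyphenyl)-4H-chromen-4-one F5.
   - BCl3 in CH2Cl2 (−78 to 0 °C) then removes the benzyl group and both peri 5-methyl ethers to give 14 directly.

2. Step 6. The arylmalonic acid may decarboxylate during activation, or the dichloride may lose HCl to a ketene that oligomerises on concentration, so that no defined bis-electrophile reaches step 7. The fallback replaces the acid chloride by an isolable active ester; it sets out from 9 and comes back at 13. Diacid 9 is condensed with pentafluorophenol and N,N'-dicyclohexylcarbodiimide (EtOAc, 0 °C) to bis(pentafluorophenyl) 2-[5,7-dimethoxy-2-(4-methoxyphenyl)-4-oxo-4H-chromen-8-yl]malonate F6. F6 can be purified and is then treated with dienolate 11 under the conditions of step 7 (elimination of pentafluorophenoxide to the ketene, then the same annulation) to give 13.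

3. Step 4. Oxidative addition and reductive elimination at the di-ortho-substituted, electron-rich C8 may be slow, so that hydrodeiodination or decomposition of the malonate outruns coupling. The fallback builds the malonate in two C–C bond formations; it sets out from 6 and comes back at 8. Iodide 6 is coupled with the Reformatsky reagent BrZnCH2CO2t-Bu (Pd(OAc)2, P(t-Bu)3·HBF4, THF, 60 °C) to tert-butyl 2-[5,7-dimethoxy-2-(4-methoxyphenyl)-4-oxo-4H-chromen-8-yl]acetate F7. Its benzylic enolate (LiN(SiMe3)2, 2.2 equiv, THF, −78 °C) is then carboxylated with di-tert-butyl dicarbonate to give 8.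

**Further compounds**

F1 | step 7 | 7-benzyloxy-5-hydroxy-2-(4-methoxyphenyl)-4H-chromen-4-one | COc1ccc(cc1)-c1cc(=O)c2c(O)cc(OCc3ccccc3)cc2o1
F2 | step 7 | 7-benzyloxy-5-hydroxy-6-iodo-2-(4-methoxyphenyl)-4H-chromen-4-one | COc1ccc(cc1)-c1cc(=O)c2c(O)c(I)c(OCc3ccccc3)cc2o1
F3 | step 7 | 7-benzyloxy-6-iodo-5-methoxy-2-(4-methoxyphenyl)-4H-chromen-4-one | COc1ccc(cc1)-c1cc(=O)c2c(OC)c(I)c(OCc3ccccc3)cc2o1
F4 | step 7 | 5,7-dimethoxy-2-(4-methoxyphenyl)-8-(4,4,5,5-tetramethyl-1,3,2-dioxaborolan-2-yl)-4H-chromen-4-one | COc1ccc(cc1)-c1cc(=O)c2c(OC)cc(OC)c(B3OC(C)(C)C(C)(C)O3)c2o1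
F5 | step 7 | 7-benzyloxy-6-[5,7-dimethoxy-2-(4-methoxyphenyl)-4-oxo-4H-chromen-8-yl]-5-methoxy-2-(4-methoxyphenyl)-4H-chromen-4-one | COc1ccc(cc1)-c1cc(=O)c2c(OC)c(-c3c(OC)cc(OC)c4c(=O)cc(-c5ccc(OC)cc5)oc34)c(OCc3ccccc3)cc2o1
F6 | step 6 | bis(pentafluorophenyl) 2-[5,7-dimethoxy-2-(4-methoxyphenyl)-4-oxo-4H-chromen-8-yl]malonate | O=C(Oc1c(F)c(F)c(F)c(F)c1F)C(C(=O)Oc1c(F)c(F)c(F)c(F)c1F)c1c(OC)cc(OC)c2c(=O)cc(-c3ccc(OC)cc3)oc12
F7 | step 4 | tert-butyl 2-[5,7-dimethoxy-2-(4-methoxyphenyl)-4-oxo-4H-chromen-8-yl]acetate | CC(C)(C)OC(=O)Cc1c(OC)cc(OC)c2c(=O)cc(-c3ccc(OC)cc3)oc12
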